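The data are calculated with constants of no real substance, and the scatter is random.

Start by counting what one flask holds. Divide the monomer in chains by the chains begun, and the average length (number-average degree of polymerisation) reads n = R·x/f. Here R is free monomer charged per pre-initiator charged, 200 in green and in violet; x is the fraction of monomer in chains; f is the share of pre-initiator that has begun a chain, at one chain each, which is a guess.

common to all: free monomer 0.30 M
- noon: pre-initiator 0.75 mM; run made earlier
- spring: pre-initiator 3 mM; run made earlier
- green: pre-initiator 1.5 mM; time 6.0 h
- violet: pre-initiator 1.5 mM; time 1.5 h

- noon (time / h: monomer in chains / %): 0.500: 0; 1.33: 1; 3.00: 9; 8.00: 39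
- spring (time / h: monomer in chains / %): 0.833: 5; 2.50: 24; 5.00: 53; 8.00: 64

(scatter of a reading: 1.5 percentage points)

- the average divides the monomer in chains by the number of chains begun, living and dead together
- the earlier runs do not show the number of chains; that part of a forecast is a guess

* which of the two ends with the longer chains by the average number of monomer units in a chain (chains begun, living or dead) ("neither" if they lie within 10%) (green / violet / neither)
* average number of monomer units in a chain (chains begun, living or dead) at the end, green
* average number of monomer units in a chain (chains begun, living or dead) at the end, violet

Weigh the factors in turn. R comes from the charges, so take it as firm. For x, compare charge times time squared with the runs. Green stands at 1.12 times noon's last reading, so take 39%. Violet lies between spring's first reading and noon's reading at 3.00 h, so take 5%; the scatter of 1.5 percentage points weighs more there, because that reading is lower than green's.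

The weak factor is f: with f equal to one, green gives 78.0. So read f from noon, taking spring's last reading, 64%, as a ceiling. Between the last two intervals of noon, the mid-time rises 2.54 times while the rate per room left, as read, rises 1.94 times, so I read chains as beginning ever more slowly, and I take a pre-initiator half-life near 4.00 h. That gives f of 64.6% in green and 22.9% in violet, so my lengths are 121 and 43.7.

The forecast says green, with 90 and 31, “Assuming one chain per pre-initiator consumed”; its green is shorter than mine.

The flask gives green, 143 against 48.3.

    initiator → spent initiator (k = 9.40 × 10⁻⁴ h⁻¹)
    monomer in chains + living end → free monomer + living end, rate k2*[living end] as long as [monomer in chains] is above zero (k = 39.0 h⁻¹)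
    free monomer + initiator → living end + monomer in chains (k = 14.0 M⁻¹ h⁻¹)
    pre-initiator → initiator (k = 0.180 h⁻¹)
    free monomer + living end → monomer in chains + living end, rate k5*[living end]*[free monomer] (k = 370 M⁻¹ h⁻¹)

The forecast's 1.36 mM of chains in green stands against a living end of 9.50 × 10⁻⁴ M at 6.00 h. With the flask's 45.3% in chains and 34% of pre-initiator left, R gives 137 for green. Now take the neighbour with 0.0060 M of pre-initiator: R falls to 50.0, 64.3% of the monomer is in chains, and 34% of its pre-initiator is left, so the reckoning gives 48.7, and that flask gives 52.2.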